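**Retrosynthetic overview**
1. Enol ester ⇐ O-acylation of the C11 acetaldehyde, itself from ozonolysis of an allyl group.
2. Rings A (pyran) and B (cyclohexane) ⇐ formed last and together, by BF3-promoted cation–olefin cyclisation of a 2-(hydroxymethyl)cyclohept-2-enone carrying the homoprenyl chain.
3. Ring C (formed first) and the 1,4-diketone ⇐ intramolecular Stetter closure: the aldehyde carbon, as a carbene-bound acyl anion, adds to the enone β-carbon.
4. Acyclic aldehyde–enone ⇐ acetal/enol-silane homologation, Wittig olefination and oxidative opening of a cyclopentanone.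
5. Cyclopentanone with both side-chain stereocentres ⇐ Cu(OTf)2/carbene-catalysed asymmetric conjugate addition and enolate allylation of 3-methylcyclopent-2-enone.

Assumption: 5-bromo-2-methylpent-2-ene, trimethyl(vinyloxy)silane and 3-methylbut-2-enoic anhydride are taken as purchasable reagents.

**Step 1**
Reactants: 1 5-bromo-2-methylpent-2-ene; 2 3-methylcyclopent-2-en-1-one; 3 3-iodoprop-1-ene
Product: 6 (2R,3S)-3-methyl-3-(4-methylpent-3-en-1-yl)-2-(prop-2-en-1-yl)cyclopentan-1-one, via Grignard reagent 4 (not isolated), via magnesium enolate 5 (not isolated)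
Conditions: Mg, Et2O, 35 °C; then 2, Cu(OTf)2 (3 mol%), chiral 4,5-diphenylimidazolinium chloride carbene precursor (4 mol%, antipode that delivers 3S), Et2O, −30 °C; then 3, DMPU, −30 → 23 °C
Reagents that add atoms: none
Why: Cu(OTf)2/chiral carbene-catalysed asymmetric conjugate addition of the Grignard reagent creates the quaternary C3 centre (S, catalyst control) and the magnesium enolate is allylated in the same flask anti to the longer C3 chain (2R, trans, expected only about 3–5:1, minor epimer removed on silica), a conjugate addition–enolate trapping domino.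

**Step 2**
Reactants: 6 (2R,3S)-3-methyl-3-(4-methylpent-3-en-1-yl)-2-(prop-2-en-1-yl)cyclopentan-1-one
Product: 8 (2R,3S)-5-hydroxy-3-methyl-3-(4-methylpent-3-en-1-yl)-2-(prop-2-en-1-yl)cyclopentan-1-one (both C5 epimers), via sodium enolate 7 (not isolated)
Conditions: NaN(SiMe3)2, THF, −78 °C; then 2-(benzenesulfonyl)-3-phenyloxaziridine, −78 °C; AcOH
Reagents that add atoms: 2-(benzenesulfonyl)-3-phenyloxaziridine, O=S(=O)(N1OC1c1ccccc1)c1ccccc1
Why: Kinetic deprotonation occurs at the unhindered C5 methylene and the sodium enolate is hydroxylated by the oxaziridine (Davis oxidation), the new carbinol centre being irrelevant because it becomes an aldehyde carbon in step 3.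

**Step 3**
Reactants: 8 (2R,3S)-5-hydroxy-3-methyl-3-(4-methylpent-3-en-1-yl)-2-(prop-2-en-1-yl)cyclopentan-1-one
Product: 10 methyl (2R,3S)-5,5-dimethoxy-3-methyl-3-(4-methylpent-3-en-1-yl)-2-(prop-2-en-1-yl)pentanoate, via ester aldehyde 9 (not isolated)
Conditions: Pb(OAc)4, MeOH/PhMe (1:1), 0 °C; then HC(OMe)3, TsOH·H2O (5 mol%), 23 °C
Reagents that add atoms: methanol, CO; trimethyl orthoformate, COC(OC)OC
Why: Criegee-type Pb(OAc)4 cleavage of the α-ketol in methanol turns the ketone carbon into the methyl ester and the carbinol carbon into the aldehyde, which is masked at once as its dimethyl acetal under acid catalysis (faster than any ene reaction with the trisubstituted alkene), and no stereocentre is touched.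

**Step 4**
Reactants: 10 methyl (2R,3S)-5,5-dimethoxy-3-methyl-3-(4-methylpent-3-en-1-yl)-2-(prop-2-en-1-yl)pentanoate; 11 1-(triphenyl-λ5-phosphanylidene)propan-2-one
Product: 13 (3E,5S,6S)-8,8-dimethoxy-6-methyl-6-(4-methylpent-3-en-1-yl)-5-(prop-2-en-1-yl)oct-3-en-2-one, via aldehyde 12 (not isolated)
Conditions: iBu2AlH (1.05 equiv), CH2Cl2, −78 °C; then 11, −78 → 40 °C; aq. potassium sodium tartrate
Reagents that add atoms: none
Why: The hindered ester stops at the aluminium hemiacetal at −78 °C and the aldehyde released on warming is intercepted in the same flask by the stabilised ylide (one-pot iBu2AlH reduction–Wittig olefination, E-selective), so the epimerisable α-branched aldehyde is never handled.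

**Step 5**
Reactants: 13 (3E,5S,6S)-8,8-dimethoxy-6-methyl-6-(4-methylpent-3-en-1-yl)-5-(prop-2-en-1-yl)oct-3-en-2-one; 14 trimethyl(vinyloxy)silane
Product: 15 (5S,6S,7E)-3-methoxy-5-methyl-5-(4-methylpent-3-en-1-yl)-9-oxo-6-(prop-2-en-1-yl)dec-7-enal (both C3 epimers)
Conditions: 14 (4 equiv), Me3SiOTf (10 mol%), CH2Cl2, −78 °C; pyridine quench
Reagents that add atoms: none
Why: Me3SiOTf ionises the dimethyl acetal to an oxocarbenium ion that is captured by the enol silane, a far better nucleophile than the tethered trisubstituted alkene (Mukaiyama-type acetal aldol addition), giving the β-methoxy aldehyde directly, and the methoxy-bearing centre forms unselectively and is erased in step 6.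

**Step 6**
Reactants: 15 (5S,6S,7E)-3-methoxy-5-methyl-5-(4-methylpent-3-en-1-yl)-9-oxo-6-(prop-2-en-1-yl)dec-7-enal
Product: 17 (5S,6S,7S)-5-methyl-5-(4-methylpent-3-en-1-yl)-7-(2-oxopropyl)-6-(prop-2-en-1-yl)cyclohept-2-en-1-one, via methoxy ketone 16 (not isolated)
Conditions: 2-(pentafluorophenyl)-6,7-dihydro-5H-pyrrolo[2,1-c][1,2,4]triazol-2-ium tetrafluoroborate (20 mol%), KN(SiMe3)2 (18 mol%), PhMe, 23 → 50 °C; then DBU (1.5 equiv), 23 °C
Reagents that add atoms: none
Why: Proposed new method: the triazolylidene turns the aldehyde carbon into a Breslow acyl-anion equivalent that adds 7-exo-trig to the enone β-carbon, joining two carbons that are both electrophilic by nature and creating the ring C ketone and the 1,4-diketone in one event, the closure being helped by the quaternary and branched carbons in the tether and kept free of a homoenolate pathway because the future ring alkene is masked as the methoxy group; the closest known reaction type is the intramolecular Stetter reaction of aliphatic aldehydes to five- and six-membered rings; DBU then expels methoxide (E1cB) to give the enone and equilibrates the new C7 centre, α to the ketone, to the trans (7S) arrangement with the neighbouring allyl group.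

**Step 7**
Reactants: 17 (5S,6S,7S)-5-methyl-5-(4-methylpent-3-en-1-yl)-7-(2-oxopropyl)-6-(prop-2-en-1-yl)cyclohept-2-en-1-one; 18 formaldehyde (37% aq.)
Product: 19 (5S,6S,7S)-2-(hydroxymethyl)-5-methyl-5-(4-methylpent-3-en-1-yl)-7-(2-oxopropyl)-6-(prop-2-en-1-yl)cyclohept-2-en-1-one
Conditions: 18 (5 equiv), DMAP (30 mol%), THF/H2O (1:1), 23 °C
Reagents that add atoms: none
Why: DMAP adds to the enone β-carbon and the resulting enolate is hydroxymethylated at C2 by formaldehyde before DMAP is expelled (Morita–Baylis–Hillman reaction), a regiospecific entry to the α-(hydroxymethyl) enone that does not enolise the 1,4-diketone and creates no stereocentre.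

**Step 8**
Reactants: 19 (5S,6S,7S)-2-(hydroxymethyl)-5-methyl-5-(4-methylpent-3-en-1-yl)-7-(2-oxopropyl)-6-(prop-2-en-1-yl)cyclohept-2-en-1-one
Product: 20 (1S,4R,8S,10S,11S,13S)-1,5,5-trimethyl-10-(2-oxopropyl)-11-(prop-2-en-1-yl)-6-oxatricyclo[6.3.2.0^4,13]tridecan-9-one
Conditions: BF3·OEt2 (20 mol%), CH2Cl2, −78 → −20 °C
Reagents that add atoms: none
Why: BF3 activation of the enone lets the trisubstituted alkene attack C3 on the only face its tether on the quaternary centre can reach (chair transition state, ring B), the tertiary cation is trapped by the primary hydroxyl, which can close only the cis-fused pyran (ring A), and protonation of the boron enolate gives the cis ring fusion α to the ketone (an epimerisable centre), so C4, C8 and C13 are all relayed from C1 in a cation–olefin cyclisation equivalent to a formal intramolecular hetero-Diels–Alder reaction.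

**Step 9**
Reactants: 20 (1S,4R,8S,10S,11S,13S)-1,5,5-trimethyl-10-(2-oxopropyl)-11-(prop-2-en-1-yl)-6-oxatricyclo[6.3.2.0^4,13]tridecan-9-one
Product: 22 2-[(1S,4R,8S,10S,11S,13S)-1,5,5-trimethyl-9-oxo-10-(2-oxopropyl)-6-oxatricyclo[6.3.2.0^4,13]tridecan-11-yl]acetaldehyde, via ozonide 21 (not isolated)
Conditions: O3, CH2Cl2, −78 °C; then PPh3, −78 → 23 °C
Reagents that add atoms: ozone, [O-][O+]=O
Why: The terminal alkene is the only C=C bond left and ozonolysis with PPh3 reduction of the ozonide cuts it to the acetaldehyde side chain without touching any stereocentre.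

**Step 10**
Reactants: 22 2-[(1S,4R,8S,10S,11S,13S)-1,5,5-trimethyl-9-oxo-10-(2-oxopropyl)-6-oxatricyclo[6.3.2.0^4,13]tridecan-11-yl]acetaldehyde; 23 3-methylbut-2-enoic anhydride
Product: 24 vibsanin E, (E)-2-[(1S,4R,8S,10S,11S,13S)-1,5,5-trimethyl-9-oxo-10-(2-oxopropyl)-6-oxatricyclo[6.3.2.0^4,13]tridecan-11-yl]ethenyl 3-methylbut-2-enoate
Conditions: 23 (2 equiv), Et3N (3 equiv), DMAP (20 mol%), CH2Cl2, 23 °C
Reagents that add atoms: none
Why: The aldehyde is enolised and O-acylated through the acyl-DMAP species far faster than the two hindered ketones (enol ester formation), and the bulky tricyclic substituent favours the E enol ester, the minor Z isomer being removed by chromatography.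

**Compound list**
1 | 5-bromo-2-methylpent-2-ene | CC(C)=CCCBr | starting material
2 | 3-methylcyclopent-2-en-1-one | CC1=CC(=O)CC1 | starting material
3 | 3-iodoprop-1-ene | C=CCI | starting material
4 | (4-methylpent-3-en-1-yl)magnesium bromide | CC(C)=CCC[Mg]Br | intermediate (not isolated)
5 | bromomagnesium (3S)-3-methyl-3-(4-methylpent-3-en-1-yl)cyclopent-1-en-1-olate | CC(C)=CCC[C@@]1(C)CCC(O[Mg]Br)=C1 | intermediate (not isolated)
6 | (2R,3S)-3-methyl-3-(4-methylpent-3-en-1-yl)-2-(prop-2-en-1-yl)cyclopentan-1-one | CC(C)=CCC[C@@]1(C)CCC(=O)[C@@H]1CC=C | intermediate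
7 | sodium (4S,5R)-4-methyl-4-(4-methylpent-3-en-1-yl)-5-(prop-2-en-1-yl)cyclopent-1-en-1-olate | CC(C)=CCC[C@@]1(C)CC=C(O[Na])[C@@H]1CC=C | intermediate (not isolated)
8 | (2R,3S)-5-hydroxy-3-methyl-3-(4-methylpent-3-en-1-yl)-2-(prop-2-en-1-yl)cyclopentan-1-one, both C5 epimers | CC(C)=CCC[C@@]1(C)CC(O)C(=O)[C@@H]1CC=C | intermediate
9 | methyl (2R,3S)-3-methyl-3-(4-methylpent-3-en-1-yl)-5-oxo-2-(prop-2-en-1-yl)pentanoate | CC(C)=CCC[C@@](C)(CC=O)[C@@H](CC=C)C(=O)OC | intermediate (not isolated)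
10 | methyl (2R,3S)-5,5-dimethoxy-3-methyl-3-(4-methylpent-3-en-1-yl)-2-(prop-2-en-1-yl)pentanoate | CC(C)=CCC[C@@](C)(CC(OC)OC)[C@@H](CC=C)C(=O)OC | intermediate
11 | 1-(triphenyl-λ5-phosphanylidene)propan-2-one | CC(=O)C=P(c1ccccc1)(c1ccccc1)c1ccccc1 | starting material
12 | (2R,3S)-5,5-dimethoxy-3-methyl-3-(4-methylpent-3-en-1-yl)-2-(prop-2-en-1-yl)pentanal | CC(C)=CCC[C@@](C)(CC(OC)OC)[C@@H](CC=C)C=O | intermediate (not isolated)
13 | (3E,5S,6S)-8,8-dimethoxy-6-methyl-6-(4-methylpent-3-en-1-yl)-5-(prop-2-en-1-yl)oct-3-en-2-one | CC(C)=CCC[C@@](C)(CC(OC)OC)[C@@H](CC=C)/C=C/C(C)=O | intermediate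
14 | trimethyl(vinyloxy)silane | C=CO[Si](C)(C)C | starting material
15 | (5S,6S,7E)-3-methoxy-5-methyl-5-(4-methylpent-3-en-1-yl)-9-oxo-6-(prop-2-en-1-yl)dec-7-enal, both C3 epimers | CC(C)=CCC[C@@](C)(CC(OC)CC=O)[C@@H](CC=C)/C=C/C(C)=O | intermediate
16 | (2S,3S,4S)-6-methoxy-4-methyl-4-(4-methylpent-3-en-1-yl)-2-(2-oxopropyl)-3-(prop-2-en-1-yl)cycloheptan-1-one, both C6 epimers | CC(=O)C[C@@H]1C(=O)CC(OC)C[C@](C)(CCC=C(C)C)[C@H]1CC=C | intermediate (not isolated)
17 | (5S,6S,7S)-5-methyl-5-(4-methylpent-3-en-1-yl)-7-(2-oxopropyl)-6-(prop-2-en-1-yl)cyclohept-2-en-1-one | CC(=O)C[C@@H]1C(=O)C=CC[C@](C)(CCC=C(C)C)[C@H]1CC=C | intermediate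
18 | formaldehyde | C=O | starting material
19 | (5S,6S,7S)-2-(hydroxymethyl)-5-methyl-5-(4-methylpent-3-en-1-yl)-7-(2-oxopropyl)-6-(prop-2-en-1-yl)cyclohept-2-en-1-one | CC(=O)C[C@@H]1C(=O)C(CO)=CC[C@](C)(CCC=C(C)C)[C@H]1CC=C | intermediate
20 | (1S,4R,8S,10S,11S,13S)-1,5,5-trimethyl-10-(2-oxopropyl)-11-(prop-2-en-1-yl)-6-oxatricyclo[6.3.2.0^4,13]tridecan-9-one | CC(=O)C[C@@H]1C(=O)[C@@H]2COC(C)(C)[C@@H]3CC[C@@](C)(C[C@@H]32)[C@H]1CC=C | intermediate
21 | 1-[(1S,4R,8S,10S,11S,13S)-1,5,5-trimethyl-9-oxo-11-(1,2,4-trioxolan-3-ylmethyl)-6-oxatricyclo[6.3.2.0^4,13]tridecan-10-yl]propan-2-one | CC(=O)C[C@@H]1C(=O)[C@@H]2COC(C)(C)[C@@H]3CC[C@@](C)(C[C@@H]32)[C@H]1CC1OCOO1 | intermediate (not isolated)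
22 | 2-[(1S,4R,8S,10S,11S,13S)-1,5,5-trimethyl-9-oxo-10-(2-oxopropyl)-6-oxatricyclo[6.3.2.0^4,13]tridecan-11-yl]acetaldehyde | CC(=O)C[C@@H]1C(=O)[C@@H]2COC(C)(C)[C@@H]3CC[C@@](C)(C[C@@H]32)[C@H]1CC=O | intermediate
23 | 3-methylbut-2-enoic anhydride | CC(C)=CC(=O)OC(=O)C=C(C)C | starting material
24 | vibsanin E, (E)-2-[(1S,4R,8S,10S,11S,13S)-1,5,5-trimethyl-9-oxo-10-(2-oxopropyl)-6-oxatricyclo[6.3.2.0^4,13]tridecan-11-yl]ethenyl 3-methylbut-2-enoate | CC(=O)C[C@@H]1C(=O)[C@@H]2COC(C)(C)[C@@H]3CC[C@@](C)(C[C@@H]32)[C@H]1/C=C/OC(=O)C=C(C)C | target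

**Totals**
Total step count: 10. Longest linear sequence: 10 steps (2 → 24).

**Steps most likely to fail**

Step 6 (seven-membered Stetter closure). Ring sizes above six are poorly precedented for this reaction, and benzoin dimerisation or loss of methanol from the aldehyde may compete. The fallback sets out from 15 and keeps the same bond but forms it reductively. SmI2 (2.5 equiv) with tBuOH in THF at −78 °C couples the aldehyde carbon to the enone β-carbon through a ketyl, giving the carbinol 1-[(1S,6S,7S)-2-hydroxy-4-methoxy-6-methyl-6-(4-methylpent-3-en-1-yl)-7-(prop-2-en-1-yl)cycloheptyl]propan-2-one F1. Dess–Martin periodinane oxidation of the carbinol comes back to the route at 16, which DBU converts into 17 as before.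

Step 7 (Morita–Baylis–Hillman reaction on a hindered seven-ring enone). The reaction may be very slow. The fallback sets out from 17. Iodine and pyridine in CH2Cl2 give the α-iodoenone (5S,6S,7S)-2-iodo-5-methyl-5-(4-methylpent-3-en-1-yl)-7-(2-oxopropyl)-6-(prop-2-en-1-yl)cyclohept-2-en-1-one F2. Stille coupling with Bu3SnCH2OH and Pd(PPh3)4 in dioxane at 80 °C then comes back to the route at 19.

Step 10 (E/Z ratio and chemoselectivity of the enol acylation). The fallback sets out from 20 and builds the E enol ester by a stereoretentive C–O coupling.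
- RuHCl(CO)(PPh3)3 in PhMe at 80 °C moves the terminal double bond inward to (1S,4R,8S,10S,11S,13S)-1,5,5-trimethyl-10-(2-oxopropyl)-11-[(1E)-prop-1-en-1-yl]-6-oxatricyclo[6.3.2.0^4,13]tridecan-9-one F3.
- Ozonolysis with PPh3 work-up gives (1S,4R,8S,10S,11S,13S)-1,5,5-trimethyl-9-oxo-10-(2-oxopropyl)-6-oxatricyclo[6.3.2.0^4,13]tridecane-11-carbaldehyde F4.
- Takai–Utimoto olefination (CrCl2, Cl2CHB(pin), LiI, THF) gives (1S,4R,8S,10S,11S,13S)-1,5,5-trimethyl-10-(2-oxopropyl)-11-[(E)-2-(4,4,5,5-tetramethyl-1,3,2-dioxaborolan-2-yl)ethenyl]-6-oxatricyclo[6.3.2.0^4,13]tridecan-9-one F5.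
- Cu(OAc)2-mediated oxidative coupling of the boronate with 3-methylbut-2-enoic acid (Et3N, 4 Å sieves, air) retains the E geometry and comes back to the route at 24.

Further compounds
F1 | step 6 | 1-[(1S,6S,7S)-2-hydroxy-4-methoxy-6-methyl-6-(4-methylpent-3-en-1-yl)-7-(prop-2-en-1-yl)cycloheptyl]propan-2-one, carbinol and methoxy epimers | CC(=O)C[C@@H]1C(O)CC(OC)C[C@](C)(CCC=C(C)C)[C@H]1CC=C
F2 | step 7 | (5S,6S,7S)-2-iodo-5-methyl-5-(4-methylpent-3-en-1-yl)-7-(2-oxopropyl)-6-(prop-2-en-1-yl)cyclohept-2-en-1-one | CC(=O)C[C@@H]1C(=O)C(I)=CC[C@](C)(CCC=C(C)C)[C@H]1CC=C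
F3 | step 10 | (1S,4R,8S,10S,11S,13S)-1,5,5-trimethyl-10-(2-oxopropyl)-11-[(1E)-prop-1-en-1-yl]-6-oxatricyclo[6.3.2.0^4,13]tridecan-9-one | CC(=O)C[C@@H]1C(=O)[C@@H]2COC(C)(C)[C@@H]3CC[C@@](C)(C[C@@H]32)[C@H]1/C=C/C
F4 | step 10 | (1S,4R,8S,10S,11S,13S)-1,5,5-trimethyl-9-oxo-10-(2-oxopropyl)-6-oxatricyclo[6.3.2.0^4,13]tridecane-11-carbaldehyde | CC(=O)C[C@@H]1C(=O)[C@@H]2COC(C)(C)[C@@H]3CC[C@@](C)(C[C@@H]32)[C@H]1C=O
F5 | step 10 | (1S,4R,8S,10S,11S,13S)-1,5,5-trimethyl-10-(2-oxopropyl)-11-[(E)-2-(4,4,5,5-tetramethyl-1,3,2-dioxaborolan-2-yl)ethenyl]-6-oxatricyclo[6.3.2.0^4,13]tridecan-9-one | CC(=O)C[C@@H]1C(=O)[C@@H]2COC(C)(C)[C@@H]3CC[C@@](C)(C[C@@H]32)[C@H]1/C=C/B1OC(C)(C)C(C)(C)O1
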